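## The problem

Compound 14 is an acylphloroglucinol. Ring A is a benzene with an isobutyryl group at C1, hydroxyls at C2, C4 and C6, and at C3 and C5 a methylene bridge to C3 of a 6-ethyl-4-hydroxy-5-methyl-2H-pyran-2-one (rings B and C, identical). There is no stereocentre, and a mirror plane through the ketone and C4–OH makes the two arms equivalent, so only connectivity and chemoselectivity need control and a two-directional synthesis is natural. The hard bonds are the two CH2–C3(pyranone) bonds, each joining two fully substituted, electron-rich π systems. The traditional condensation of a free phloroglucinol and a free 4-hydroxypyranone with a formaldehyde equivalent runs through quinone methides and cannot tell the partners apart: it gives aryl–CH2–aryl and pyranone–CH2–pyranone products beside the mixed bridge, and the ambident pyranone enolate also alkylates on oxygen. The functional groups are delicate: the triphenol oxidises easily, the pyranones are vinylogous acids that quench organometallics and open with hydroxide or alkoxide, and the doubly activated bridges can be cleaved or scrambled by hot acid or base. All five hydroxyls therefore stay masked until the last step and are unmasked cold. A different bond construction is possible because each bridge carbon is benzylic to ring A and bonded to pyranone C3, an sp2 carbon between the lactone carbonyl C2 and the oxygen-bearing C4. C3 and C5 of a trimethoxyphenyl ketone are its most nucleophilic ring positions and accept CH2Cl, and pyranone C3 is the enol carbon and accepts bromine, so both ends of each bridge are available as halides of different hybridisation that a nickel catalyst can tell apart.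

## Retrosynthesis

**14 to 13 (five O–C bonds).** The last operation is removal of five ether groups from 13. Ring A carries methyl ethers because they must survive AlCl3 and the HCl/formaldehyde medium of the chloromethylation. The pyranone oxygens carry benzyl and not methyl: a 4-methoxy-2-pyranone is a vinylogous carbonate, and its BBr3 adduct is a stabilised alkoxypyrylium-type species that gives up methyl reluctantly, so a global demethylation would be likely to stall at rings B and C. Benzyl leaves under the same BBr3 treatment far more easily and can also be removed by hydrogenolysis. The forward reaction must cleave all five ethers in the cold without disturbing the bridges.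

**13 to 11 and two molecules of 7 (both CH2–C3 bonds, through 12).** Cutting at the pyranone side of each bridge gives a bis(benzylic chloride) 11 and a 3-bromopyranone 7, both electrophiles. The neighbouring cut at the aryl–CH2 bond would need a 3-(halomethyl)pyranone, itself a masked quinone-methide-type electrophile, and a Friedel–Crafts reaction on an arene already deactivated by the ketone. The same cut in classical polarity (pyranone enolate plus benzylic halide) requires the free 4-hydroxyl and brings back O- against C-alkylation. The cross-electrophile version keeps every oxygen etherified, so no quinone methide and no O-alkylation can arise. The precursors are much simpler: 11 is a C15 arene and 7 a monocyclic bromide. The forward reaction must couple twice on one molecule and must favour cross-coupling over benzyl–benzyl and pyranone–pyranone dimerisation.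

**11 to 10 to 8 and 9 (two aryl–CH2Cl bonds, then the aryl–acyl bond).** Both chloromethyl groups are removed to give ketone 10, whose two free ring positions are equivalent and each lies ortho, ortho and para to a methoxyl. Ketone 10 comes from 1,3,5-trimethoxybenzene 8 and isobutyryl chloride 9 by Friedel–Crafts acylation. The order is fixed: benzylic chlorides would not survive a Friedel–Crafts acylation, while the acyl group, twisted out of conjugation by two ortho methoxyls, leaves the ring reactive enough for a double Blanc reaction.

**7 to 6 to 5 (O–benzyl, then C3–Br).** Removing benzyl gives bromo-enol 6 and removing bromine gives hydroxypyranone 5. Brominating before benzylating is preferred: the free enol reacts with NBS at C3 under ionic conditions, so no radical bromination of the ethyl or methyl side chains is risked, and with C3 occupied the benzylation can only go to oxygen.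

**5 to 2 and 3, and 2 to 1 (C4–C5 and O1–C2 of the pyranone).** The ring is opened to the silyl enol ether 2 of pentan-3-one 1 and malonyl dichloride 3, by way of acyl chloride 4. The symmetric ketone places ethyl at C6 and methyl at C5 without any regiochemical question, and the whole heterocycle arises from two bulk chemicals in two steps.

## Roads not taken

**Alternative 1:** The pyranone rings are cut at O1–C6. The precursor is the bis(ynone) di-tert-butyl keto ester A1; a cationic phosphine–gold catalyst would activate both alkynes so that each ester carbonyl oxygen attacks the ethyl-bearing alkyne carbon, with loss of the tert-butyl groups, to give bis(hydroxypyranone) A2.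
- Merits: the benzylic C–C bonds would come from ordinary β-keto ester alkylation with a dichloride such as 11, a polarity-matched and very reliable reaction, and the ring closure is mild and catalytic. In that respect it is safer than a double cross-electrophile coupling.
- Weak points: A2 has hydrogen at C5 of both pyranones, because that carbon is the alkyne carbon that is protonated after cyclisation. The two methyl groups of the target would have to be added afterwards at a position that is not the natural nucleophilic site of a 4-hydroxypyranone, probably by halogenation and cross-coupling on both rings. A1 is a doubly enolisable ynone that can cyclise through the wrong oxygen or add conjugatively to itself.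
- Comparison: the chosen plan brings in rings B and C complete and correctly substituted and is shorter; it pays with a more demanding coupling step.

**Alternative 2:** The cut is at the aryl–C(=O) and the neighbouring aryl–O bond. A fluoride source would turn the fully substituted ortho-silylaryl triflate A3 into an aryne that inserts into the C(acyl)–O bond of isobutyric acid A5, giving the ortho-hydroxyaryl ketone A4.
- Merits: ketone and one free phenol arrive in a single step. The regiochemistry is favourable, since the methoxyl next to the aryne directs the carboxylate oxygen to the distal carbon and the acyl group to the proximal one. One ether fewer has to be cleaved at the end, which is better than the chosen plan.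
- Weak points: A3 must already carry both pyranonylmethyl arms, so the bridge bonds, the real difficulty, still have to be made by some other method. A3 is a hexasubstituted benzene that needs a long preparation, and a hindered aryne bearing two lactones and an α-branched acid partner invite ene, addition and simple O-arylation side reactions. A4 also keeps pyranone methyl ethers, whose cleavage is doubtful.
- Comparison: the chosen plan installs the ketone in its first arene step on a commercial compound and keeps the hard step for the bonds that matter.

**Alternative 3:** Ring A itself is cut. Heating the 3-methoxycyclobutenone A6 with the methyl ynol ether A7 would give a vinylketene, [2+2] addition, four-electron ring opening and six-electron closure to phenol A8.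
- Merits: the substitution pattern of ring A is set with complete regiocontrol and without electrophilic aromatic substitution, the reaction needs no metal, and the two arms enter separately, which would be an advantage for unsymmetrical analogues.
- Weak points: it builds a benzene ring that can be bought with the right oxygenation. A6 and A7 each need a pyranone C3–CH2 bond, so the O- against C-alkylation problem returns twice, in two different syntheses. A7 is a sensitive alkoxyalkyne. A8 still needs acylation at the crowded position between two methoxyls and then deprotection.
- Comparison: the chosen plan is much shorter and uses the symmetry of the target; it gives up the possibility of differentiating the arms, which this target does not require.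

Key step: step 7

Assumption: enol ether 2 is used as the mixture of double-bond isomers formed on silylation, since both give the same pyranone 5. Acyl chloride 4 is a racemic, enolisable intermediate whose stereocentre disappears on ring closure.

## Route

Step 1
Reactants: 1 pentan-3-one
Product: 2 trimethyl(pent-2-en-3-yloxy)silane (E/Z mixture)
Conditions: TMSOTf, Et3N, CH2Cl2, 0 °C to rt
Reagents that add atoms: trimethylsilyl trifluoromethanesulfonate, C[Si](C)(C)OS(=O)(=O)C(F)(F)F
Why: Soft enolisation and O-silylation of a symmetric ketone, so only one regioisomer of the silyl enol ether can form; the double-bond geometry is irrelevant because it is lost in step 2.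

Step 2
Reactants: 2 trimethyl(pent-2-en-3-yloxy)silane, 3 malonyl dichloride
Product: 5 6-ethyl-4-hydroxy-5-methyl-2H-pyran-2-one, via 4-methyl-3,5-dioxoheptanoyl chloride 4 (not isolated)
Conditions: Et2O, −78 °C to rt
Reagents that add atoms: none
Why: Known pyranone synthesis from silyl enol ethers and malonyl dichloride: C-acylation at the enol ether carbon gives 4, whose ethyl ketone enol oxygen then closes onto the second acid chloride, placing ethyl at C6, methyl at C5 and the free enol at C4.

Step 3
Reactants: 5 6-ethyl-4-hydroxy-5-methyl-2H-pyran-2-one
Product: 6 3-bromo-6-ethyl-4-hydroxy-5-methyl-2H-pyran-2-one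
Conditions: NBS (1.0 equiv), CH2Cl2, 0 °C, dark
Reagents that add atoms: N-bromosuccinimide, O=C1CCC(=O)N1Br
Why: Electrophilic bromination of the enol at C3, the only unsubstituted nucleophilic ring carbon since C5 carries methyl; cold ionic conditions without light or initiator avoid radical attack on the side chains, and one equivalent avoids a 3,3-dibromide.

Step 4
Reactants: 6 3-bromo-6-ethyl-4-hydroxy-5-methyl-2H-pyran-2-one
Product: 7 4-(benzyloxy)-3-bromo-6-ethyl-5-methyl-2H-pyran-2-one
Conditions: BnBr, K2CO3, DMF, rt
Reagents that add atoms: benzyl bromide, BrCc1ccccc1
Why: Williamson O-alkylation of the vinylogous acid anion; C3 is blocked by bromine so C-benzylation is shut off, and anion alkylation of 4-hydroxy-2-pyranones is expected to give the 4-alkoxy-2-pyranone rather than the 2-alkoxy-4-pyranone.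

Step 5
Reactants: 8 1,3,5-trimethoxybenzene, 9 isobutyryl chloride (2-methylpropanoyl chloride)
Product: 10 2-methyl-1-(2,4,6-trimethoxyphenyl)propan-1-one
Conditions: AlCl3 (1.1 equiv), CH2Cl2, 0 °C
Reagents that add atoms: none
Why: Friedel–Crafts acylation of an arene with three equivalent activated positions; the ketone deactivates the product against a second acylation, and low temperature with a short reaction time limits AlCl3-mediated cleavage of the ortho methyl ethers.

Step 6
Reactants: 10 2-methyl-1-(2,4,6-trimethoxyphenyl)propan-1-one
Product: 11 1-[3,5-bis(chloromethyl)-2,4,6-trimethoxyphenyl]-2-methylpropan-1-one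
Conditions: (CH2O)n (excess), HCl (gas), AcOH, 50 °C
Reagents that add atoms: formaldehyde (as paraformaldehyde), C=O; hydrogen chloride, Cl
Why: Blanc chloromethylation at the two equivalent free positions, each ortho, ortho and para to a methoxyl and meta to the twisted acyl group; excess formaldehyde and HCl should drive both positions and suppress diarylmethane formation, as in the known exhaustive halomethylation of 1,3,5-trimethoxybenzene.

Step 7
Reactants: 11 1-[3,5-bis(chloromethyl)-2,4,6-trimethoxyphenyl]-2-methylpropan-1-one, 7 4-(benzyloxy)-3-bromo-6-ethyl-5-methyl-2H-pyran-2-one (two equivalents enter the product, three are used)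
Product: 13 1-{3,5-bis[(4-(benzyloxy)-6-ethyl-5-methyl-2-oxo-2H-pyran-3-yl)methyl]-2,4,6-trimethoxyphenyl}-2-methylpropan-1-one, via monocoupled chloromethyl ketone 12 (not isolated)
Conditions: NiBr2(dme) (20 mol %), 4,4'-di-tert-butyl-2,2'-bipyridine (24 mol %), NaI, DMA, undivided cell, reticulated vitreous carbon cathode, Zn anode, constant current, rt; 11 added slowly to 7
Reagents that add atoms: none
Why: Cathodic reduction turns the bipyridine-ligated NiBr2 into zerovalent nickel, which adds oxidatively to the C3–Br bond of 7, an electron-poor alkenyl bromide next to the lactone carbonyl, to give a divalent pyranonylnickel bromide. Monovalent nickel, left after each reductive elimination or formed at the cathode, abstracts the halogen from a CH2Cl group of 11 (partly after chloride–iodide exchange by NaI); the benzylic radical is captured by the divalent pyranonylnickel species and reductive elimination from trivalent nickel forms the CH2–C3 bond. The closest known reaction type is the nickel-catalysed reductive cross-electrophile coupling of aryl or alkenyl bromides with benzylic chlorides, driven by zinc or manganese powder or by a cathode with a sacrificial anode. No ring is closed and no stereocentre is formed; the cycle runs at the first CH2Cl group to give 12 and again at the second to give 13. The step needs cross-selectivity over bibenzyl and bipyranone formation, which rests on the two halides being activated by different mechanisms: two-electron oxidative addition at C(sp2)–Br and halogen-atom abstraction at the benzylic C–Cl. Keeping 7 in excess and feeding 11 slowly reinforces this, so that each benzylic radical meets a pyranonylnickel species and not another radical. Holding the current at the nickel couple should keep the hindered aryl ketone, the lactones and the benzyl ethers from direct reduction, and with every oxygen etherified neither a quinone methide nor an O-alkylated pyranone can form.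

Step 8
Reactants: 13 1-{3,5-bis[(4-(benzyloxy)-6-ethyl-5-methyl-2-oxo-2H-pyran-3-yl)methyl]-2,4,6-trimethoxyphenyl}-2-methylpropan-1-one
Product: 14 3,3'-{[2,4,6-trihydroxy-5-(2-methylpropanoyl)-1,3-phenylene]bis(methylene)}bis(6-ethyl-4-hydroxy-5-methyl-2H-pyran-2-one) (CNP0277086.0)
Conditions: BBr3 (10 equiv), CH2Cl2, −78 °C to rt; H2O, 0 °C
Reagents that add atoms: none
Why: Lewis acid ether cleavage: bromide should remove the benzyl groups from the pyranone oxygens first, the two methyl ethers ortho to the ketone follow with chelation assistance and the central one last; ring A has no free carbon and the phenols stay bound as borates until hydrolysis, which should keep them from attacking pyranone C4.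

## Compound list

1 | pentan-3-one | CCC(=O)CC | starting material
2 | trimethyl(pent-2-en-3-yloxy)silane (E/Z mixture) | CC=C(CC)O[Si](C)(C)C | intermediate
3 | malonyl dichloride (propanedioyl dichloride) | O=C(Cl)CC(Cl)=O | starting material
4 | 4-methyl-3,5-dioxoheptanoyl chloride (racemic, not isolated) | CCC(=O)C(C)C(=O)CC(Cl)=O | intermediate
5 | 6-ethyl-4-hydroxy-5-methyl-2H-pyran-2-one | CCc1oc(=O)cc(O)c1C | intermediate
6 | 3-bromo-6-ethyl-4-hydroxy-5-methyl-2H-pyran-2-one | CCc1oc(=O)c(Br)c(O)c1C | intermediate
7 | 4-(benzyloxy)-3-bromo-6-ethyl-5-methyl-2H-pyran-2-one | CCc1oc(=O)c(Br)c(OCc2ccccc2)c1C | intermediate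
8 | 1,3,5-trimethoxybenzene | COc1cc(OC)cc(OC)c1 | starting material
9 | isobutyryl chloride (2-methylpropanoyl chloride) | CC(C)C(Cl)=O | starting material
10 | 2-methyl-1-(2,4,6-trimethoxyphenyl)propan-1-one | CC(C)C(=O)c1c(OC)cc(OC)cc1OC | intermediate
11 | 1-[3,5-bis(chloromethyl)-2,4,6-trimethoxyphenyl]-2-methylpropan-1-one | CC(C)C(=O)c1c(OC)c(CCl)c(OC)c(CCl)c1OC | intermediate
12 | 1-{3-(chloromethyl)-5-[(4-(benzyloxy)-6-ethyl-5-methyl-2-oxo-2H-pyran-3-yl)methyl]-2,4,6-trimethoxyphenyl}-2-methylpropan-1-one (not isolated) | CC(C)C(=O)c1c(OC)c(CCl)c(OC)c(Cc2c(OCc3ccccc3)c(C)c(CC)oc2=O)c1OC | intermediate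
13 | 1-{3,5-bis[(4-(benzyloxy)-6-ethyl-5-methyl-2-oxo-2H-pyran-3-yl)methyl]-2,4,6-trimethoxyphenyl}-2-methylpropan-1-one | CC(C)C(=O)c1c(OC)c(Cc2c(OCc3ccccc3)c(C)c(CC)oc2=O)c(OC)c(Cc2c(OCc3ccccc3)c(C)c(CC)oc2=O)c1OC | intermediate
14 | 3,3'-{[2,4,6-trihydroxy-5-(2-methylpropanoyl)-1,3-phenylene]bis(methylene)}bis(6-ethyl-4-hydroxy-5-methyl-2H-pyran-2-one) | CCc1oc(=O)c(Cc2c(O)c(Cc3c(O)c(C)c(CC)oc3=O)c(O)c(C(=O)C(C)C)c2O)c(O)c1C | target

## Step count and risks

Total: 8 steps. Longest linear sequence: 6 steps (steps 1, 2, 3, 4, 7, 8); the arene branch (steps 5 and 6) joins at step 7.

**Step 7 (key step).** The benzylic radicals may dimerise, which with a bis-electrophile means oligomerisation. Bromide 7 may be reduced to the debrominated pyranone. Capture at two positions that are each flanked on both sides may be slow, so that the reaction stops at the stage of 12. Fallback: from 11, LiCl-mediated zinc insertion (Zn dust, LiCl, THF, rt) should give the bis(benzylic zinc chloride) 1-{3,5-bis[(chlorozincio)methyl]-2,4,6-trimethoxyphenyl}-2-methylpropan-1-one F1. A Negishi coupling of F1 with 7 (Pd(OAc)2, SPhos, THF, rt to 50 °C; zerovalent palladium formed in the flask) returns to the route at 13. The same bonds are then made in defined polarity, benzylic nucleophile and pyranone electrophile, and benzylic zinc reagents tolerate a hindered ketone.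

**Step 6.** The very reactive trimethoxybenzylic chlorides may alkylate unreacted or monochloromethylated arene to diarylmethane oligomers. The second chloromethylation may lag, and the chlorides may hydrolyse on work-up. Fallback: from 10, Rieche formylation (Cl2CHOCH3, TiCl4, CH2Cl2, 0 °C to rt) to the dialdehyde 2,4,6-trimethoxy-5-(2-methylpropanoyl)benzene-1,3-dicarbaldehyde F2, in which each formyl group deactivates rather than activates. NaBH4 in MeOH at 0 °C should reduce the aldehydes and spare the hindered, twisted ketone, giving 1-[3,5-bis(hydroxymethyl)-2,4,6-trimethoxyphenyl]-2-methylpropan-1-one F3. SOCl2 in CH2Cl2 at 0 °C then returns to the route at 11.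

**Step 8.** The benzyl groups set free by BBr3 may be transferred to ring A or its oxygens. Cleavage of the central methyl ether, which has no chelating neighbour, may stay incomplete. On long exposure an ortho phenol may condense onto pyranone C4. Fallback: from 13, hydrogenolysis (H2, Pd/C, EtOAc, rt) removes both benzyl groups as an inert hydrocarbon and gives 1-{3,5-bis[(6-ethyl-4-hydroxy-5-methyl-2-oxo-2H-pyran-3-yl)methyl]-2,4,6-trimethoxyphenyl}-2-methylpropan-1-one F4. BBr3 (CH2Cl2, −78 to 0 °C) then has only the three aryl methyl ethers to cleave and returns to the route at 14.

**Step 4.** Alkylation may go to the lactone carbonyl oxygen, giving the 2-benzyloxy-4-pyranone isomer, and the α-bromo enolate may lose bromine under basic conditions. Fallback: from 5, Mitsunobu O-benzylation (BnOH, PPh3, DIAD, THF, 0 °C to rt), which is selective for O4 of 4-hydroxy-2-pyranones, gives 4-(benzyloxy)-6-ethyl-5-methyl-2H-pyran-2-one F5. NBS in MeCN in the dark then brominates C3 and returns to the route at 7, bypassing 6.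

## Further compounds

F1 | step 7 | 1-{3,5-bis[(chlorozincio)methyl]-2,4,6-trimethoxyphenyl}-2-methylpropan-1-one | CC(C)C(=O)c1c(OC)c(C[Zn]Cl)c(OC)c(C[Zn]Cl)c1OC
F2 | step 6 | 2,4,6-trimethoxy-5-(2-methylpropanoyl)benzene-1,3-dicarbaldehyde | CC(C)C(=O)c1c(OC)c(C=O)c(OC)c(C=O)c1OC
F3 | step 6 | 1-[3,5-bis(hydroxymethyl)-2,4,6-trimethoxyphenyl]-2-methylpropan-1-one | CC(C)C(=O)c1c(OC)c(CO)c(OC)c(CO)c1OC
F4 | step 8 | 1-{3,5-bis[(6-ethyl-4-hydroxy-5-methyl-2-oxo-2H-pyran-3-yl)methyl]-2,4,6-trimethoxyphenyl}-2-methylpropan-1-one | CC(C)C(=O)c1c(OC)c(Cc2c(O)c(C)c(CC)oc2=O)c(OC)c(Cc2c(O)c(C)c(CC)oc2=O)c1OC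
F5 | step 4 | 4-(benzyloxy)-6-ethyl-5-methyl-2H-pyran-2-one | CCc1oc(=O)cc(OCc2ccccc2)c1C
A1 | alternative 1 | di-tert-butyl 2,2'-{[2,4,6-trimethoxy-5-(2-methylpropanoyl)-1,3-phenylene]bis(methylene)}bis(3-oxohept-4-ynoate) (mixture of diastereomers) | CC(C)C(=O)c1c(OC)c(CC(C(=O)OC(C)(C)C)C(=O)C#CCC)c(OC)c(CC(C(=O)OC(C)(C)C)C(=O)C#CCC)c1OC
A2 | alternative 1 | 1-{3,5-bis[(6-ethyl-4-hydroxy-2-oxo-2H-pyran-3-yl)methyl]-2,4,6-trimethoxyphenyl}-2-methylpropan-1-one | CC(C)C(=O)c1c(OC)c(Cc2c(O)cc(CC)oc2=O)c(OC)c(Cc3c(O)cc(CC)oc3=O)c1OC
A3 | alternative 2 | 2,4-bis[(6-ethyl-4-methoxy-5-methyl-2-oxo-2H-pyran-3-yl)methyl]-3,5-dimethoxy-6-(trimethylsilyl)phenyl trifluoromethanesulfonate | C[Si](C)(C)c1c(OC)c(Cc2c(OC)c(C)c(CC)oc2=O)c(OC)c(Cc2c(OC)c(C)c(CC)oc2=O)c1OS(=O)(=O)C(F)(F)F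
A4 | alternative 2 | 1-{2-hydroxy-4,6-dimethoxy-3,5-bis[(6-ethyl-4-methoxy-5-methyl-2-oxo-2H-pyran-3-yl)methyl]phenyl}-2-methylpropan-1-one | CC(C)C(=O)c1c(O)c(Cc2c(OC)c(C)c(CC)oc2=O)c(OC)c(Cc3c(OC)c(C)c(CC)oc3=O)c1OC
A5 | alternative 2 | isobutyric acid (2-methylpropanoic acid) | CC(C)C(=O)O
A6 | alternative 3 | 4-[(6-ethyl-4-methoxy-5-methyl-2-oxo-2H-pyran-3-yl)methyl]-3-methoxycyclobut-2-en-1-one (racemic) | COC1=CC(=O)C1Cc2c(OC)c(C)c(CC)oc2=O
A7 | alternative 3 | 6-ethyl-4-methoxy-3-(3-methoxyprop-2-yn-1-yl)-5-methyl-2H-pyran-2-one | COC#CCc1c(OC)c(C)c(CC)oc1=O
A8 | alternative 3 | 2,6-bis[(6-ethyl-4-methoxy-5-methyl-2-oxo-2H-pyran-3-yl)methyl]-3,5-dimethoxyphenol | Oc1c(Cc2c(OC)c(C)c(CC)oc2=O)c(OC)cc(OC)c1Cc3c(OC)c(C)c(CC)oc3=O
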